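I start from two constants that the earlier runs give.

| flask | substrate | partner | capture agent | remark | time |
|---|---|---|---|---|---|
| Friday's | 17 mM | 1.1 equiv | 1.7 mM | run made earlier |  |
| Saturday's | 17 mM | 1.5 equiv | 1.7 mM | run made earlier |  |
| Tuesday's | 17 mM | 2.4 equiv | 1.7 mM | run made earlier |  |
| Monday's | 8.5 mM | 1.1 equiv | 1.7 mM | run made earlier |  |
| ochre | 17 mM | 1.10 equiv (fed, over 64.0 min) | 1.70 mM | a stirred flask in which partner is dosed at a steady rate over 64.0 min without added volume, worked up at 80 min | 80 min |
| blue | 17 mM | 1.10 equiv | 1.70 mM | everything together in a closed stirred flask, run for 80 min | 80 min |
| amber | 17 mM (fed, over 64.0 min) | 1.10 equiv | 1.70 mM | a stirred flask in which substrate is dosed at a steady rate over 64.0 min without added volume, worked up at 80 min | 80 min |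
| grey | 17 mM | 1.10 equiv | 1.70 mM | one stirred flow tank at steady state, fed with the mixture as stated, mean residence time 80 min |  |

- Friday's (time / min: open intermediate / %, target / %): 4.00: 26.3, 0.9; 8.00: 43.5, 2.6; 20.0: 63.3, 12.8; 50.0: 52.6, 34.1
- Saturday's (time / min: open intermediate / %, target / %): 6.00: 35.3, 2.2; 15.0: 56.4, 11.3; 30.0: 57.3, 27.3; 50.0: 44.8, 43.9
- Tuesday's (time / min: open intermediate / %, target / %): 4.00: 24.6, 2.2; 8.00: 39.6, 6.1; 20.0: 51.2, 24.9; 50.0: 30.2, 60.9
- Monday's (time / min: open intermediate / %, target / %): 6.00: 36.4, 1.2; 15.0: 64.0, 3.8; 30.0: 75.6, 11.2; 50.0: 70.5, 19.4

(each reading ± 0.3 percentage points)

- the stated concentrations are those of everything mixed, before any reaction; amounts are the same in each set-up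
- what was read earlier has a scatter of 0.3 percentage points, one standard deviation
- the feed brings no volume worth counting
- the earlier runs were made in a closed, stirred flask

1. the set-up with the highest amount of open intermediate at the outlet or at the end, in percent of the substrate put in ("none" if the first two lie within 2 percentage points) (ochre / blue / amber / grey / none)
2. amount of open intermediate at the outlet or at the end, in percent of the substrate put in, ochre
3. amount of open intermediate at the outlet or at the end, in percent of the substrate put in, blue
4. amount of open intermediate at the outlet or at the end, in percent of the substrate put in, amber
5. amount of open intermediate at the outlet or at the end, in percent of the substrate put in, grey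

1. Friday's first reading gives the constant of substrate turning into open intermediate, about 0.0794 min⁻¹, so a portion of substrate waits about 12.6 min on average.

2. From Friday's readings at 20.0 min and 50.0 min, I take what the substrate supplied, subtract the change in open intermediate, and divide by the mean amount held. This reading over that window gives the survival life, the time in which open intermediate falls by a factor e at this charge and partner, a life I treat as pseudo-first-order: 59.4 min. Monday's run, at half the charge of substrate with the same equivalents of partner, reads 117 min, twice as long, so with the equivalents of partner held I let the life go inversely with the charge.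

3. The zero of the scale is a feed of no length, where amber and blue are the same flask. Feeding moves the mean birth of open intermediate later by 32.0 min. I reckon its mean age at the end as 67.4 min in blue and 35.4 min in amber.

4. The price of feeding is the substrate still unconverted in amber, a fraction 0.0550 of the charge by my reckoning.

5. So I expect open intermediate at the end to be a fraction of the charge of 0.322 in blue and a larger 0.521 in amber.

6. For the opposite outcome, in this reckoning, the life would have to reach 566 min before blue drew level with amber, which is 9.53 times the reading. What to watch is the leftover substrate and the open intermediate at the end.

The forecast names amber: ochre 42%, blue 37%, amber 53%, grey 41%, on the ground that “low early intermediate limits both losses and feeding ends late”. My blue stands lower than its figure.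

The set-up that comes out highest is amber, with amber 54.1%, ochre 43.8%, blue 37.7% and grey 41.9%.

substrate → open intermediate (k = 0.00130 s⁻¹); partner → second intermediate (k = 0.0180 s⁻¹); open intermediate + second intermediate → target (k = 0.0150 M⁻¹ s⁻¹); 2 open intermediate → homo product (k = 0.00370 M⁻¹ s⁻¹); second intermediate + capture agent → trapped intermediate (k = 0.530 M⁻¹ s⁻¹) At the end amber holds 8.22% homo product, about half of blue's 16.2%. For the same flask as amber at 4.2 mM of substrate, with the equivalents of partner held, my inverse rule puts the survival life at 241 min, and the same age and leftover give a fraction 0.816. That flask ends at 82.3%.

(The readings were generated by integration for an exercise; the scatter is artificial.)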